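**Strategy.** Ring B is a cyclohexene whose C8=C9 double bond lies opposite the C5–C6 edge, so the decalin is opened by a retro-Diels–Alder cut into a C7=C8–C9=C10 diene and a C5=C6 dienophile linked by the C1–C4 chain of ring A. An auxiliary-controlled intramolecular Diels–Alder reaction of an acyclic trienimide should close ring A and ring B together through the ring-fusion bond C5–C10 and the C6–C7 bond, creating the quaternary C10, the C5 centre and the tetrasubstituted alkene in one operation. The acyl carbon on C6 is then excised to a C6 ketone, whose α face guides the entry of the 7α and 6β oxygens.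

Key step: step 12

Remark: labdane numbering is used throughout (C20 is the methyl on C10; β is the face of C20, α the opposite face), and (2E)-3-methylpent-2-en-4-yn-1-ol is taken as available in geometrically pure form.

Step 1
Reactants: 1 ethyl 5-bromo-2,2-dimethylpentanoate
Product: 2 5-bromo-2,2-dimethylpentanal
Conditions: iBu2AlH (1.1 equiv), CH2Cl2, −78 °C; aq. potassium sodium tartrate
Reagents that add atoms: none
Why: Partial hydride reduction of an α,α-disubstituted ester should stop at the aldehyde because the hindered aluminium hemiacetal survives at −78 °C until work-up, and the primary bromide is inert.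

Step 2
Reactants: 2 5-bromo-2,2-dimethylpentanal
Product: 3 5-bromo-1,1-dimethoxy-2,2-dimethylpentane
Conditions: HC(OMe)3, TsOH·H2O (cat.), MeOH, rt
Reagents that add atoms: trimethyl orthoformate, COC(OC)OC
Why: Acid-catalysed acetalization masks the future C5 aldehyde so that the bromide can be turned into an organometallic reagent.

Step 3
Reactants: 3 5-bromo-1,1-dimethoxy-2,2-dimethylpentane; 4 ethyl but-2-ynoate
Product: 8 ethyl (2Z)-2-iodo-8,8-dimethoxy-3,7,7-trimethyloct-2-enoate, via Grignard reagent 5 (not isolated), via alkylcopper 6 (not isolated), via alkenylcopper 7 (not isolated)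
Conditions: Mg, THF, 40 °C; CuBr·SMe2 (1 equiv), −40 °C; 4, −78 °C; I2, −78 to −20 °C
Reagents that add atoms: iodine, II
Why: syn-Carbocupration of the alkynoate places the tether on C10 cis to copper on C9 and the C20 methyl cis to the ester, and iodinolysis with retention at low temperature should fix this tetrasubstituted geometry.

Step 4
Reactants: 9 (2E)-3-methylpent-2-en-4-yn-1-ol
Product: 10 tert-butyl{[(2E)-3-methylpent-2-en-4-yn-1-yl]oxy}diphenylsilane
Conditions: t-BuPh2SiCl, imidazole, DMF, rt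
Reagents that add atoms: tert-butyl(chloro)diphenylsilane, CC(C)(C)[Si](Cl)(c1ccccc1)c1ccccc1
Why: Silylation protects the future C15 alcohol with a group that should survive organometallic, Lewis-acid and oxidative steps and leave under fluoride without touching acetates.

Step 5
Reactants: 10 tert-butyl{[(2E)-3-methylpent-2-en-4-yn-1-yl]oxy}diphenylsilane
Product: 11 tert-butyl{[(2E)-3-methylpenta-2,4-dien-1-yl]oxy}diphenylsilane
Conditions: H2 (1 atm), Pd/CaCO3 poisoned with Pb(OAc)2, quinoline, hexane, rt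
Reagents that add atoms: none
Why: Lindlar-type semihydrogenation should reduce the terminal alkyne to the vinyl group and leave the (E)-trisubstituted alkene, the later C13=C14, unchanged.

Step 6
Reactants: 11 tert-butyl{[(2E)-3-methylpenta-2,4-dien-1-yl]oxy}diphenylsilane; 8 ethyl (2Z)-2-iodo-8,8-dimethoxy-3,7,7-trimethyloct-2-enoate
Product: 13 ethyl (2E)-2-[(3E)-5-{[tert-butyl(diphenyl)silyl]oxy}-3-methylpent-3-en-1-yl]-8,8-dimethoxy-3,7,7-trimethyloct-2-enoate, via alkylborane 12 (not isolated)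
Conditions: 11, 9-BBN-H, THF, 0 °C to rt; then 8, PdCl2(dppf) (5 mol%), AsPh3, Cs2CO3, DMF/H2O, rt
Reagents that add atoms: none
Why: 9-BBN should hydroborate only the monosubstituted vinyl group at its terminus, and the B-alkyl Suzuki–Miyaura coupling of the α-iodo enoate proceeds with retention, so the side chain on C9 ends cis to the tether on C10.

Step 7
Reactants: 13 ethyl (2E)-2-[(3E)-5-{[tert-butyl(diphenyl)silyl]oxy}-3-methylpent-3-en-1-yl]-8,8-dimethoxy-3,7,7-trimethyloct-2-enoate
Product: 14 (3E)-3-[(3E)-5-{[tert-butyl(diphenyl)silyl]oxy}-3-methylpent-3-en-1-yl]-9,9-dimethoxy-2,4,8,8-tetramethylnon-3-en-2-ol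
Conditions: MeMgBr (4 equiv), THF, 0 °C to rt
Reagents that add atoms: methylmagnesium bromide, C[Mg]Br
Why: Double Grignard addition to the ester gives the tertiary allylic alcohol and delivers C7 and C17; conjugate addition is blocked by the fully substituted β-carbon.

Step 8
Reactants: 14 (3E)-3-[(3E)-5-{[tert-butyl(diphenyl)silyl]oxy}-3-methylpent-3-en-1-yl]-9,9-dimethoxy-2,4,8,8-tetramethylnon-3-en-2-ol
Product: 15 tert-butyl{[(2E,6E)-11,11-dimethoxy-3,7,10,10-tetramethyl-6-(prop-1-en-2-yl)undeca-2,6-dien-1-yl]oxy}diphenylsilane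
Conditions: methyl N-(triethylammoniosulfonyl)carbamate (Burgess reagent), toluene, 50 °C
Reagents that add atoms: none
Why: syn-Elimination through the sulfamate can only take a methyl hydrogen, so the isopropenyl group (C8=C7) forms and completes the diene without disturbing the C9=C10 geometry.

Step 9
Reactants: 15 tert-butyl{[(2E,6E)-11,11-dimethoxy-3,7,10,10-tetramethyl-6-(prop-1-en-2-yl)undeca-2,6-dien-1-yl]oxy}diphenylsilane
Product: 16 (6E)-7-[(3E)-5-{[tert-butyl(diphenyl)silyl]oxy}-3-methylpent-3-en-1-yl]-2,2,6,8-tetramethylnona-6,8-dienal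
Conditions: oxalic acid, wet SiO2, CH2Cl2, rt
Reagents that add atoms: water, O
Why: Mild acetal hydrolysis should free the non-enolizable C5 aldehyde while the silyl ether and the diene remain intact.

Step 10
Reactants: 17 (4S)-4-benzyl-1,3-oxazolidin-2-one; 18 (diethoxyphosphoryl)acetic acid
Product: 20 diethyl {2-[(4S)-4-benzyl-2-oxo-1,3-oxazolidin-3-yl]-2-oxoethyl}phosphonate, via mixed anhydride 19 (not isolated)
Conditions: t-BuCOCl, Et3N, THF, −20 °C; then 17, LiCl, rt
Reagents that add atoms: none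
Why: N-Acylation of the oxazolidinone through the mixed pivalic anhydride gives the phosphonate that carries the chiral auxiliary.

Step 11
Reactants: 16 (6E)-7-[(3E)-5-{[tert-butyl(diphenyl)silyl]oxy}-3-methylpent-3-en-1-yl]-2,2,6,8-tetramethylnona-6,8-dienal; 20 diethyl {2-[(4S)-4-benzyl-2-oxo-1,3-oxazolidin-3-yl]-2-oxoethyl}phosphonate
Product: 21 (4S)-4-benzyl-3-[(2E,8E)-9-[(3E)-5-{[tert-butyl(diphenyl)silyl]oxy}-3-methylpent-3-en-1-yl]-4,4,8,10-tetramethylundeca-2,8,10-trienoyl]-1,3-oxazolidin-2-one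
Conditions: LiCl, DBU, MeCN, rt
Reagents that add atoms: none
Why: Horner–Wadsworth–Emmons olefination of the neopentyl aldehyde with the stabilized phosphonate should give the (E)-enoyl imide, the C5=C6 dienophile.

Step 12
Reactants: 21 (4S)-4-benzyl-3-[(2E,8E)-9-[(3E)-5-{[tert-butyl(diphenyl)silyl]oxy}-3-methylpent-3-en-1-yl]-4,4,8,10-tetramethylundeca-2,8,10-trienoyl]-1,3-oxazolidin-2-one
Product: 22 (4S)-4-benzyl-3-{[15-{[tert-butyl(diphenyl)silyl]oxy}labda-8,13E-dien-6α-yl]carbonyl}-1,3-oxazolidin-2-one (trans-fused; 5α-H; 10β-CH3)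
Conditions: Me2AlCl (1.5 equiv), CH2Cl2, −30 to 0 °C; 1 M HCl
Reagents that add atoms: none
Why: Me2AlCl converts the (E)-enoyl imide into a cationic bidentate aluminium chelate locked s-cis, and the electron-rich C7=C8–C9=C10 diene adds across C5=C6 in a concerted but asynchronous [4+2] cycloaddition in which the C5–C10 bond is the more advanced one. The closest known reaction type is the oxazolidinone-auxiliary-controlled intramolecular Diels–Alder reaction of (2E)-trienimides to trans-fused decalins. Ring B is closed as the new cyclohexene of the cycloaddition (C5–C10 and C6–C7 formed, C8=C9 left as the alkene), and ring A is closed in the type 1 mode, the C1–C4 tether folding as a chair between diene terminus C10 and dienophile carbon C5. The endo position of the chelated acyl group together with the (E) dienophile puts H5 and the acyl group on the α face and makes the fusion trans, the diene geometry fixed in step 3 (tether outside, methyl inside) puts C20 on the β face of C10, and the benzyl group of the (4S) auxiliary shields the Re face of C6 so that both bonds form on the Si faces of C6 and C5. The step needs endo over exo selectivity and enough reactivity at a diene terminus that carries an inside methyl group; the chelated cationic dienophile, the Thorpe–Ingold effect of the C4 methyl groups and the four-atom tether are meant to secure both.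

Step 13
Reactants: 22 (4S)-4-benzyl-3-{[15-{[tert-butyl(diphenyl)silyl]oxy}labda-8,13E-dien-6α-yl]carbonyl}-1,3-oxazolidin-2-one
Product: 23 15-{[tert-butyl(diphenyl)silyl]oxy}labda-8,13E-diene-6α-carboxylic acid
Conditions: LiOH, H2O2, THF/H2O, 0 °C; Na2SO3; 1 M HCl
Reagents that add atoms: hydrogen peroxide, OO
Why: Lithium hydroperoxide attacks the exocyclic imide carbonyl selectively, releasing the auxiliary and the acid without affecting the unactivated alkenes.

Step 14
Reactants: 23 15-{[tert-butyl(diphenyl)silyl]oxy}labda-8,13E-diene-6α-carboxylic acid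
Product: 26 15-{[tert-butyl(diphenyl)silyl]oxy}labda-8,13E-dien-6-one, via dilithium enediolate 24 (not isolated), via hydroperoxy acid 25 (not isolated)
Conditions: LiN(iPr)2 (2.5 equiv), THF/HMPA, −78 to 0 °C; O2, −78 °C; aq. NH4Cl, rt
Reagents that add atoms: oxygen, O=O
Why: Oxidative decarboxylation: the carboxylate enediolate is oxygenated at C6, and the α-hydroperoxy acid loses CO2 and water to the C6 ketone, which erases the temporary C6 centre and leaves the trans fusion at C5 untouched.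

Step 15
Reactants: 26 15-{[tert-butyl(diphenyl)silyl]oxy}labda-8,13E-dien-6-one
Product: 28 15-{[tert-butyl(diphenyl)silyl]oxy}-7α-hydroxylabda-8,13E-dien-6-one, via potassium dienolate 27 (not isolated)
Conditions: KN(SiMe3)2, THF, −78 °C; 2-(benzenesulfonyl)-3-phenyloxaziridine, −78 °C; aq. NH4Cl
Reagents that add atoms: 2-(benzenesulfonyl)-3-phenyloxaziridine, O=S(=O)(N1OC1c1ccccc1)c1ccccc1
Why: C7 is deprotonated because it is both α to the ketone and allylic, and oxaziridine enolate hydroxylation at the α-carbon of the dienolate should occur on the α face, anti to the angular C20 methyl, keeping the alkene at C8=C9.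

Step 16
Reactants: 28 15-{[tert-butyl(diphenyl)silyl]oxy}-7α-hydroxylabda-8,13E-dien-6-one
Product: 29 15-{[tert-butyl(diphenyl)silyl]oxy}labda-8,13E-diene-6β,7α-diol
Conditions: NaBH4, MeOH/CH2Cl2, −40 to 0 °C
Reagents that add atoms: none
Why: Hydride reduction from the α face, the β face being blocked by the 1,3-diaxial C20 and 4β methyl groups, should give the axial 6β alcohol trans to the 7α hydroxyl.

Step 17
Reactants: 29 15-{[tert-butyl(diphenyl)silyl]oxy}labda-8,13E-diene-6β,7α-diol
Product: 30 15-{[tert-butyl(diphenyl)silyl]oxy}labda-8,13E-diene-6β,7α-diyl diacetate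
Conditions: Ac2O, DMAP, Et3N, CH2Cl2, 40 °C
Reagents that add atoms: acetic anhydride, CC(=O)OC(C)=O
Why: DMAP-catalysed acylation should esterify both secondary alcohols, including the hindered axial 6β hydroxyl, while C15 stays silylated.

Step 18
Reactants: 30 15-{[tert-butyl(diphenyl)silyl]oxy}labda-8,13E-diene-6β,7α-diyl diacetate
Product: 31 (5S,6S,7S,10S)-6β,7α-diacetoxylabda-8,13E-dien-15-ol (CNP0187815.1)
Conditions: Bu4NF, AcOH, THF, rt
Reagents that add atoms: none
Why: Fluoride desilylation buffered with acetic acid frees the primary allylic alcohol without cleaving or shifting the two acetates.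

**Compound list**

1 | ethyl 5-bromo-2,2-dimethylpentanoate | CCOC(=O)C(C)(C)CCCBr | starting material
2 | 5-bromo-2,2-dimethylpentanal | O=CC(C)(C)CCCBr | intermediate
3 | 5-bromo-1,1-dimethoxy-2,2-dimethylpentane | COC(OC)C(C)(C)CCCBr | intermediate
4 | ethyl but-2-ynoate | CCOC(=O)C#CC | starting material
5 | (5,5-dimethoxy-4,4-dimethylpentyl)magnesium bromide | COC(OC)C(C)(C)CCC[Mg]Br | intermediate
6 | (5,5-dimethoxy-4,4-dimethylpentyl)copper | COC(OC)C(C)(C)CCC[Cu] | intermediate
7 | [(2Z)-1-ethoxy-8,8-dimethoxy-3,7,7-trimethyl-1-oxooct-2-en-2-yl]copper | COC(OC)C(C)(C)CCC/C(C)=C(\[Cu])C(=O)OCC | intermediate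
8 | ethyl (2Z)-2-iodo-8,8-dimethoxy-3,7,7-trimethyloct-2-enoate | COC(OC)C(C)(C)CCC/C(C)=C(\I)C(=O)OCC | intermediate
9 | (2E)-3-methylpent-2-en-4-yn-1-ol | C#C/C(C)=C/CO | starting material
10 | tert-butyl{[(2E)-3-methylpent-2-en-4-yn-1-yl]oxy}diphenylsilane | C#C/C(C)=C/CO[Si](c1ccccc1)(c1ccccc1)C(C)(C)C | intermediate
11 | tert-butyl{[(2E)-3-methylpenta-2,4-dien-1-yl]oxy}diphenylsilane | C=C/C(C)=C/CO[Si](c1ccccc1)(c1ccccc1)C(C)(C)C | intermediate
12 | 9-[(3E)-5-{[tert-butyl(diphenyl)silyl]oxy}-3-methylpent-3-en-1-yl]-9-borabicyclo[3.3.1]nonane | B1(CC/C(C)=C/CO[Si](c2ccccc2)(c2ccccc2)C(C)(C)C)C2CCCC1CCC2 | intermediate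
13 | ethyl (2E)-2-[(3E)-5-{[tert-butyl(diphenyl)silyl]oxy}-3-methylpent-3-en-1-yl]-8,8-dimethoxy-3,7,7-trimethyloct-2-enoate | COC(OC)C(C)(C)CCC/C(C)=C(\CC/C(C)=C/CO[Si](c1ccccc1)(c1ccccc1)C(C)(C)C)C(=O)OCC | intermediate
14 | (3E)-3-[(3E)-5-{[tert-butyl(diphenyl)silyl]oxy}-3-methylpent-3-en-1-yl]-9,9-dimethoxy-2,4,8,8-tetramethylnon-3-en-2-ol | COC(OC)C(C)(C)CCC/C(C)=C(\CC/C(C)=C/CO[Si](c1ccccc1)(c1ccccc1)C(C)(C)C)C(C)(C)O | intermediate
15 | tert-butyl{[(2E,6E)-11,11-dimethoxy-3,7,10,10-tetramethyl-6-(prop-1-en-2-yl)undeca-2,6-dien-1-yl]oxy}diphenylsilane | COC(OC)C(C)(C)CCC/C(C)=C(\CC/C(C)=C/CO[Si](c1ccccc1)(c1ccccc1)C(C)(C)C)C(C)=C | intermediate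
16 | (6E)-7-[(3E)-5-{[tert-butyl(diphenyl)silyl]oxy}-3-methylpent-3-en-1-yl]-2,2,6,8-tetramethylnona-6,8-dienal | O=CC(C)(C)CCC/C(C)=C(\CC/C(C)=C/CO[Si](c1ccccc1)(c1ccccc1)C(C)(C)C)C(C)=C | intermediate
17 | (4S)-4-benzyl-1,3-oxazolidin-2-one | O=C1N[C@@H](Cc2ccccc2)CO1 | starting material
18 | (diethoxyphosphoryl)acetic acid | CCOP(=O)(CC(=O)O)OCC | starting material
19 | (diethoxyphosphoryl)acetic 2,2-dimethylpropanoic anhydride | CCOP(=O)(CC(=O)OC(=O)C(C)(C)C)OCC | intermediate
20 | diethyl {2-[(4S)-4-benzyl-2-oxo-1,3-oxazolidin-3-yl]-2-oxoethyl}phosphonate | CCOP(=O)(CC(=O)N1C(=O)OC[C@@H]1Cc1ccccc1)OCC | intermediate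
21 | (4S)-4-benzyl-3-[(2E,8E)-9-[(3E)-5-{[tert-butyl(diphenyl)silyl]oxy}-3-methylpent-3-en-1-yl]-4,4,8,10-tetramethylundeca-2,8,10-trienoyl]-1,3-oxazolidin-2-one | O=C(/C=C/C(C)(C)CCC/C(C)=C(\CC/C(C)=C/CO[Si](c1ccccc1)(c1ccccc1)C(C)(C)C)C(C)=C)N1C(=O)OC[C@@H]1Cc1ccccc1 | intermediate
22 | (4S)-4-benzyl-3-{[15-{[tert-butyl(diphenyl)silyl]oxy}labda-8,13E-dien-6α-yl]carbonyl}-1,3-oxazolidin-2-one (trans-fused; 5α-H; 10β-CH3) | O=C([C@H]1CC(C)=C(CC/C(C)=C/CO[Si](c3ccccc3)(c3ccccc3)C(C)(C)C)[C@@]2(C)CCCC(C)(C)[C@H]12)N1C(=O)OC[C@@H]1Cc1ccccc1 | intermediate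
23 | 15-{[tert-butyl(diphenyl)silyl]oxy}labda-8,13E-diene-6α-carboxylic acid | OC(=O)[C@H]1CC(C)=C(CC/C(C)=C/CO[Si](c3ccccc3)(c3ccccc3)C(C)(C)C)[C@@]2(C)CCCC(C)(C)[C@H]12 | intermediate
24 | dilithium enediolate of acid 23 (C6 trigonal) | [Li+].[Li+].[O-]C([O-])=C1CC(C)=C(CC/C(C)=C/CO[Si](c3ccccc3)(c3ccccc3)C(C)(C)C)[C@@]2(C)CCCC(C)(C)[C@H]12 | intermediate
25 | 6-hydroperoxy-15-{[tert-butyl(diphenyl)silyl]oxy}labda-8,13E-diene-6-carboxylic acid (C6 epimers) | OOC1(C(=O)O)CC(C)=C(CC/C(C)=C/CO[Si](c3ccccc3)(c3ccccc3)C(C)(C)C)[C@@]2(C)CCCC(C)(C)[C@H]12 | intermediate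
26 | 15-{[tert-butyl(diphenyl)silyl]oxy}labda-8,13E-dien-6-one (5α-H; 10β-CH3) | O=C1CC(C)=C(CC/C(C)=C/CO[Si](c3ccccc3)(c3ccccc3)C(C)(C)C)[C@@]2(C)CCCC(C)(C)[C@H]12 | intermediate
27 | potassium 6,8-dienolate of ketone 26 | [K+].[O-]C1=CC(C)=C(CC/C(C)=C/CO[Si](c3ccccc3)(c3ccccc3)C(C)(C)C)[C@@]2(C)CCCC(C)(C)[C@H]12 | intermediate
28 | 15-{[tert-butyl(diphenyl)silyl]oxy}-7α-hydroxylabda-8,13E-dien-6-one | O=C1[C@@H](O)C(C)=C(CC/C(C)=C/CO[Si](c3ccccc3)(c3ccccc3)C(C)(C)C)[C@@]2(C)CCCC(C)(C)[C@H]12 | intermediate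
29 | 15-{[tert-butyl(diphenyl)silyl]oxy}labda-8,13E-diene-6β,7α-diol | O[C@@H]1[C@@H](O)C(C)=C(CC/C(C)=C/CO[Si](c3ccccc3)(c3ccccc3)C(C)(C)C)[C@@]2(C)CCCC(C)(C)[C@H]12 | intermediate
30 | 15-{[tert-butyl(diphenyl)silyl]oxy}labda-8,13E-diene-6β,7α-diyl diacetate | CC(=O)O[C@@H]1[C@@H](OC(C)=O)C(C)=C(CC/C(C)=C/CO[Si](c3ccccc3)(c3ccccc3)C(C)(C)C)[C@@]2(C)CCCC(C)(C)[C@H]12 | intermediate
31 | (5S,6S,7S,10S)-6β,7α-diacetoxylabda-8,13E-dien-15-ol | CC(=O)O[C@@H]1[C@@H](OC(C)=O)C(C)=C(CC/C(C)=C/CO)[C@@]2(C)CCCC(C)(C)[C@H]12 | target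

**Step count and risks**

Total step count: 18. Longest linear sequence: 15 steps (steps 1, 2, 3, 6, 7, 8, 9, 11, 12, 13, 14, 15, 16, 17, 18).

Step 12 (key cycloaddition). What may go wrong: Lewis-acid-induced cationic isomerization or oligomerization of the electron-rich tetrasubstituted diene may outrun cycloaddition, and part of the material may pass through the exo mode, which gives the cis ring fusion. Fallback, covalent iminium catalysis in place of auxiliary and Lewis acid: aldehyde 16 would be treated with (triphenylphosphoranylidene)acetaldehyde to give the (2E)-trienal F1. F1 should cyclize under catalysis by the L-phenylalanine-derived (2S,5S)-5-benzyl-2-tert-butyl-3-methylimidazolidin-4-one trifluoroacetate, whose benzyl group should shield the same Re faces, to the bicyclic 6α-carbaldehyde F2. Aerobic copper-mediated deformylation (Cu(OAc)2, 2,2'-bipyridine, DABCO, O2, DMF) would then give ketone 26, where the route is rejoined.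

Step 6 (B-alkyl coupling at the tetrasubstituted iodoalkene). What may go wrong: slow coupling lets β-hydride elimination of the alkylpalladium and protodeboronation consume the borane, and the alkene geometry may leak. Fallback, the C9–C11 bond by enolate alkylation and the C10–C1 bond by iron-catalysed coupling: diene 11 would be hydroborated to borane 12 and iodinated (I2, NaOMe) to the homoallylic iodide F3. Alkylation of ethyl acetoacetate (K2CO3, acetone) would give the keto ester F4, and (E)-selective enol tosylation (TsCl, N-methylimidazole, Et3N) the enol tosylate F5. Fe(acac)3-catalysed coupling of F5 with Grignard reagent 5 would return ester 13.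

Step 14 (oxidative decarboxylation). What may go wrong: incomplete enolization of the hindered carboxylate at C6, whose axial β hydrogen is flanked by the C20 and 4β methyl groups, or autoxidation at the allylic positions during oxygenation. Fallback, radical decarboxylation in place of enolate oxygenation: acid 23 would be converted through its acid chloride and the sodium salt of 1-hydroxypyridine-2-thione into the Barton ester F6. Photolysis under O2 with t-BuSH followed by P(OMe)3 would give the C6 alcohol F7 as an epimer mixture, and Dess–Martin oxidation would give ketone 26.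

**Further compounds**

F1 | step 12 | (2E,8E)-9-[(3E)-5-{[tert-butyl(diphenyl)silyl]oxy}-3-methylpent-3-en-1-yl]-4,4,8,10-tetramethylundeca-2,8,10-trienal | O=C/C=C/C(C)(C)CCC/C(C)=C(\CC/C(C)=C/CO[Si](c1ccccc1)(c1ccccc1)C(C)(C)C)C(C)=C
F2 | step 12 | 15-{[tert-butyl(diphenyl)silyl]oxy}labda-8,13E-diene-6α-carbaldehyde | O=C[C@H]1CC(C)=C(CC/C(C)=C/CO[Si](c3ccccc3)(c3ccccc3)C(C)(C)C)[C@@]2(C)CCCC(C)(C)[C@H]12
F3 | step 6 | tert-butyl{[(2E)-5-iodo-3-methylpent-2-en-1-yl]oxy}diphenylsilane | ICC/C(C)=C/CO[Si](c1ccccc1)(c1ccccc1)C(C)(C)C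
F4 | step 6 | ethyl (5E)-2-acetyl-7-{[tert-butyl(diphenyl)silyl]oxy}-5-methylhept-5-enoate | CCOC(=O)C(CC/C(C)=C/CO[Si](c1ccccc1)(c1ccccc1)C(C)(C)C)C(C)=O
F5 | step 6 | ethyl (2E)-2-[(3E)-5-{[tert-butyl(diphenyl)silyl]oxy}-3-methylpent-3-en-1-yl]-3-{[(4-methylphenyl)sulfonyl]oxy}but-2-enoate | CCOC(=O)/C(CC/C(C)=C/CO[Si](c1ccccc1)(c1ccccc1)C(C)(C)C)=C(\C)OS(=O)(=O)c1ccc(C)cc1
F6 | step 14 | 2-thioxopyridin-1(2H)-yl 15-{[tert-butyl(diphenyl)silyl]oxy}labda-8,13E-diene-6α-carboxylate | S=C1C=CC=CN1OC(=O)[C@H]1CC(C)=C(CC/C(C)=C/CO[Si](c3ccccc3)(c3ccccc3)C(C)(C)C)[C@@]2(C)CCCC(C)(C)[C@H]12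
F7 | step 14 | 15-{[tert-butyl(diphenyl)silyl]oxy}labda-8,13E-dien-6-ol (C6 epimers) | OC1CC(C)=C(CC/C(C)=C/CO[Si](c3ccccc3)(c3ccccc3)C(C)(C)C)[C@@]2(C)CCCC(C)(C)[C@H]12
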